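Seconds per turn of the free catalyst are the unit to reckon in for this flask.

    catalyst intermediate A → catalyst intermediate B (k1 = 120 s⁻¹)
    catalyst intermediate B → free catalyst + product (k2 = 120 s⁻¹)
    starting material + free catalyst → catalyst intermediate A (k3 = 38000 M⁻¹ s⁻¹)

starting material 0.0010 M; free catalyst 1.0 µM; time 6.0 min

- the reaction counts as stopped when no species that holds the starting material changes by six tenths of a point or more over the second half of the time
- run time (flask): 6.0 min

- at 6.0 min, what has stopped the reaction, if anything has (it is still moving / all of the starting material has reacted / no working catalyst is left)
- part of the starting material gone at 6.0 min
- the product standing at 6.0 min, as a percentage of the starting material charged
- amount of product if the flask were left three thousand times as long, in percent of the starting material charged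

- One turn of the catalyst has two parts: a wait for capture, which lengthens as [starting material] falls, and a hold on catalyst intermediates A and B, which stays at 0.0167 s.
- The wait equals the hold at a crossing of 1.58 mM, which is higher than the charge, so in this flask the wait is the longer part from the start.
- Summed over the charge, the turns give two times: the push-through time 16.7 s, which is the hold multiplied by the turns each catalyst must make, and the search time, the inverse of the capture constant times the catalyst charged 26.3 s.
- The search time is longer by a factor of 1.57, so the two are of like size and the early decay is not first-order. Once the fraction left is small, the decay is close to pseudo-first-order: after a delay of one push-through time, [starting material] falls by a factor e in each search time.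
- My reckoning for this flask: the run holds 13.1 search times after the delay, which leaves <0.001% of the starting material. No step destroys the catalyst, and its charge is 0.100% of the starting material, so I expect essentially full conversion to product, now and later.
- The forecast gives all of the starting material has reacted, with 100% gone, 100% product and 100% in the long run, starting from “The catalyst is never destroyed”.
- The simulation gives all of the starting material has reacted, with >99.9% gone, >99.9% product and 100% in the long run.
- The half-life of starting material by capture, 0.40 min at 0.444 min, is shorter than the run of 6.0 min.
- At 3.00 min the flask holds 0.201% starting material, and the search time gives 0.201% left for that moment.
- A neighbour flask with the same charges is read at 1.5 min: the search time gives 6.16% left, and the computed flask holds 5.94% starting material and 94.1% product.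

(The numbers were set for the occasion; the flask was simulated.)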